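**Retrosynthetic overview**

1. Ring C (tetronic acid; O1, C2, C3, C4, C5; side chain C1'–C9') is made last, in one flask, from ynone 16 and CO2. CO2 is captured at C3, then the ring closes through the O1–C5 bond by anti attack of the carboxylate on the silver-bound alkyne, which also fixes the 5Z alkene.
2. Ynone 16 comes from terminal alkyne 14 and N-methoxy-N-methylpropanamide; 14 comes from primary alcohol 12 by oxidation and one-carbon homologation.
3. The C8'=C9' bond of the diene comes from a Horner–Wadsworth–Emmons union of allylic phosphonate 11 with furan aldehyde 7.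
4. Phosphonate 11 comes from geranyl bromide (6'E alkene bought) by Arbuzov reaction, SeO2 oxidation of the E-methyl and hydroxyl-directed asymmetric hydrogenation, which sets C2' as S.
5. Aldehyde 7 comes from 3,4-dibromofuran (ring A) and furan-3-carbaldehyde (ring B). Rings A and B are bought intact, so ring C is the only ring formed.

Assumption: Ru(OAc)2[(S)-BINAP] is taken to add H2 to allylic alcohol 10 from the same face of the C=C–CH2–OH unit as with geraniol (which gives (R)-citronellol); on 10 that face gives 7S. The configuration of 11 is confirmed as its Mosher ester before it is carried on, and the (R)-ligand is used if the sense proves opposite.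

**Route**

Step 1
Reactants: 1 3,4-dibromofuran; 2 furan-3-carbaldehyde
Product: 4 (4-bromofuran-3-yl)(furan-3-yl)methanol (racemic), via 3-bromo-4-lithiofuran 3 (not isolated)
Conditions: n-BuLi (1.0 equiv), Et2O, −78 °C, 20 min; then 2, −78 °C; H2O
Reagents that add atoms: none
Why: Bromine–lithium exchange of one C–Br bond at −78 °C is faster than a second exchange or ring opening, and the 3-furyllithium adds 1,2 to the aldehyde (halogen–metal exchange/carbonyl addition); the carbinol centre is racemic and is removed in step 2.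

Step 2
Reactants: 4 (4-bromofuran-3-yl)(furan-3-yl)methanol
Product: 5 3-bromo-4-(furan-3-ylmethyl)furan
Conditions: Et3SiH (3 equiv), CF3CO2H (3 equiv), CH2Cl2, −20 → 0 °C
Reagents that add atoms: none
Why: Ionic hydrogenation, in which the carbocation stabilised by two 3-furyl groups is trapped by silane hydride faster than it can alkylate another furan at low temperature.

Step 3
Reactants: 5 3-bromo-4-(furan-3-ylmethyl)furan
Product: 7 4-(furan-3-ylmethyl)furan-3-carbaldehyde, via 3-(furan-3-ylmethyl)-4-lithiofuran 6 (not isolated)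
Conditions: n-BuLi (1.05 equiv), THF, −78 °C; DMF, −78 → 0 °C; H2O
Reagents that add atoms: N,N-dimethylformamide, CN(C)C=O
Why: Bromine–lithium exchange at −78 °C is much faster than deprotonation of the furan or CH2 positions, and the aryllithium is formylated by DMF (Bouveault formylation).

Step 4
Reactants: 8 geranyl bromide, (2E)-1-bromo-3,7-dimethylocta-2,6-diene
Product: 9 diethyl [(2E)-3,7-dimethylocta-2,6-dien-1-yl]phosphonate
Conditions: P(OEt)3 (3 equiv, neat), 130 °C, EtBr distilled off
Reagents that add atoms: triethyl phosphite, CCOP(OCC)OCC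
Why: Michaelis–Arbuzov reaction by SN2 attack of phosphorus at the primary allylic carbon, which leaves the 2E alkene untouched.

Step 5
Reactants: 9 diethyl [(2E)-3,7-dimethylocta-2,6-dien-1-yl]phosphonate
Product: 10 diethyl [(2E,6E)-8-hydroxy-3,7-dimethylocta-2,6-dien-1-yl]phosphonate
Conditions: SeO2 (0.3 equiv), t-BuOOH (3 equiv), salicylic acid (0.1 equiv), CH2Cl2, 0 °C → rt
Reagents that add atoms: tert-butyl hydroperoxide, CC(C)(C)OO
Why: Riley allylic oxidation under catalytic SeO2/t-BuOOH conditions, where the ene reaction and [2,3]-shift occur at the more electron-rich terminal trisubstituted alkene and oxidise its E-methyl group, giving the 6E allylic alcohol.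

Step 6
Reactants: 10 diethyl [(2E,6E)-8-hydroxy-3,7-dimethylocta-2,6-dien-1-yl]phosphonate
Product: 11 diethyl [(2E,7S)-8-hydroxy-3,7-dimethyloct-2-en-1-yl]phosphonate
Conditions: Ru(OAc)2[(S)-BINAP] (1 mol %), H2 (50 atm), MeOH, 25 °C
Reagents that add atoms: none
Why: Noyori hydroxyl-directed asymmetric hydrogenation, in which only the alkene held on ruthenium through the allylic alkoxide is reduced and the (S)-BINAP pocket delivers H2 to the face that gives 7S, while the allylic phosphonate alkene has no protic handle and stays 2E.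

Step 7
Reactants: 11 diethyl [(2E,7S)-8-hydroxy-3,7-dimethyloct-2-en-1-yl]phosphonate; 7 4-(furan-3-ylmethyl)furan-3-carbaldehyde
Product: 12 (2S,6E,8E)-9-[4-(furan-3-ylmethyl)furan-3-yl]-2,6-dimethylnona-6,8-dien-1-ol
Conditions: KOtBu (2.2 equiv), THF, −20 °C; then 7, −20 °C → rt; H2O
Reagents that add atoms: none
Why: Horner–Wadsworth–Emmons olefination of the allylic phosphonate anion (the alkoxide is a spectator) with the heteroaryl aldehyde, which gives the new disubstituted alkene E through the reversible, anti-selective adduct and keeps the existing trisubstituted E alkene.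

Step 8
Reactants: 12 (2S,6E,8E)-9-[4-(furan-3-ylmethyl)furan-3-yl]-2,6-dimethylnona-6,8-dien-1-ol
Product: 14 3-[(1E,3E,8S)-4,8-dimethyldeca-1,3-dien-9-yn-1-yl]-4-(furan-3-ylmethyl)furan, via (2S)-dienal 13 (not isolated)
Conditions: Dess–Martin periodinane (1.2 equiv), CH2Cl2, 0 °C → rt; then MeOH, K2CO3 (4 equiv), dimethyl (1-diazo-2-oxopropyl)phosphonate (1.5 equiv), 0 °C → rt
Reagents that add atoms: dimethyl (1-diazo-2-oxopropyl)phosphonate, COP(=O)(OC)C(=[N+]=[N-])C(C)=O
Why: Dess–Martin oxidation followed in the same flask by Ohira–Bestmann (Seyferth–Gilbert) homologation, so the α-methyl aldehyde is never isolated and is converted at 0 °C under K2CO3/MeOH, conditions under which such aldehydes keep their configuration.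

Step 9
Reactants: 14 3-[(1E,3E,8S)-4,8-dimethyldeca-1,3-dien-9-yn-1-yl]-4-(furan-3-ylmethyl)furan
Product: 16 (6S,10E,12E)-13-[4-(furan-3-ylmethyl)furan-3-yl]-6,10-dimethyltrideca-10,12-dien-4-yn-3-one, via lithium acetylide 15 (not isolated)
Conditions: n-BuLi (1.05 equiv), THF, −78 °C; EtC(O)N(OMe)Me, −78 → −20 °C; HCl (2 M in Et2O, 2.2 equiv), −78 °C
Reagents that add atoms: N-methoxy-N-methylpropanamide, CCC(=O)N(C)OC
Why: Acylation of the lithium acetylide with a Weinreb amide, whose chelated tetrahedral adduct prevents over-addition, while the cold acid quench protonates the released N,O-dimethylhydroxylamine before it can add to the ynone.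

Step 10
Reactants: 16 (6S,10E,12E)-13-[4-(furan-3-ylmethyl)furan-3-yl]-6,10-dimethyltrideca-10,12-dien-4-yn-3-one
Product: 18 (5Z)-5-{(2S,6E,8E)-9-[4-(furan-3-ylmethyl)furan-3-yl]-2,6-dimethylnona-6,8-dien-1-ylidene}-4-hydroxy-3-methylfuran-2(5H)-one, via β-keto carboxylate 17 (not isolated)
Conditions: AgOAc (10 mol %), MTBD (7-methyl-1,5,7-triazabicyclo[4.4.0]dec-5-ene, 2.5 equiv), CO2 (1.0 MPa), MeCN, 25 °C, dark; then aq. citric acid (pH 3)
Reagents that add atoms: carbon dioxide, O=C=O
Why: Proposed new method: silver-catalysed carboxylative 5-exo-dig lactonisation of an alkyl-substituted ynone that carries a stereocentre at its propargylic carbon. MTBD enolises the ethyl ketone at its only α-CH2 and the enolate is C-carboxylated by CO2 to β-keto carboxylate 17; monovalent silver (AgOAc) then activates the alkyne for anti attack of the carboxylate oxygen at the proximal alkyne carbon (O1–C5 bond), and protodeargentation with retention places H trans to O1, which gives the 5Z alkene, before enolisation gives the 4-hydroxy tautomer. In the enolate/carboxylate dianion the alkyne is no longer conjugated to a ketone, which disfavours both 6-endo conjugate closure and deprotonation of the propargylic C2'–H, so the stereocentre from step 6 should be carried through. The closest known reaction types are the silver acetate/amidine incorporation of CO2 into simple achiral conjugated ynones to give tetronic acids and the silver-catalysed lactonisation of (Z)-2-en-4-ynoic acids to (Z)-ylidene butenolides; neither has been shown on a ynone with an epimerisable tertiary propargylic centre and an acid-sensitive furyl diene.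

**Compound list**

1 | 3,4-dibromofuran | Brc1cocc1Br | starting material
2 | furan-3-carbaldehyde | O=Cc1ccoc1 | starting material
3 | 3-bromo-4-lithiofuran | [Li]c1cocc1Br | intermediate (not isolated)
4 | (4-bromofuran-3-yl)(furan-3-yl)methanol (racemic) | OC(c1ccoc1)c1cocc1Br | intermediate
5 | 3-bromo-4-(furan-3-ylmethyl)furan | Brc1cocc1Cc1ccoc1 | intermediate
6 | 3-(furan-3-ylmethyl)-4-lithiofuran | [Li]c1cocc1Cc1ccoc1 | intermediate (not isolated)
7 | 4-(furan-3-ylmethyl)furan-3-carbaldehyde | O=Cc1cocc1Cc1ccoc1 | intermediate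
8 | geranyl bromide, (2E)-1-bromo-3,7-dimethylocta-2,6-diene | CC(C)=CCC/C(C)=C/CBr | starting material
9 | diethyl [(2E)-3,7-dimethylocta-2,6-dien-1-yl]phosphonate | CC(C)=CCC/C(C)=C/CP(=O)(OCC)OCC | intermediate
10 | diethyl [(2E,6E)-8-hydroxy-3,7-dimethylocta-2,6-dien-1-yl]phosphonate | OC/C(C)=C/CC/C(C)=C/CP(=O)(OCC)OCC | intermediate
11 | diethyl [(2E,7S)-8-hydroxy-3,7-dimethyloct-2-en-1-yl]phosphonate | OC[C@@H](C)CCC/C(C)=C/CP(=O)(OCC)OCC | intermediate
12 | (2S,6E,8E)-9-[4-(furan-3-ylmethyl)furan-3-yl]-2,6-dimethylnona-6,8-dien-1-ol | OC[C@@H](C)CCC/C(C)=C/C=C/c1cocc1Cc1ccoc1 | intermediate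
13 | (2S,6E,8E)-9-[4-(furan-3-ylmethyl)furan-3-yl]-2,6-dimethylnona-6,8-dienal | O=C[C@@H](C)CCC/C(C)=C/C=C/c1cocc1Cc1ccoc1 | intermediate (not isolated)
14 | 3-[(1E,3E,8S)-4,8-dimethyldeca-1,3-dien-9-yn-1-yl]-4-(furan-3-ylmethyl)furan | C#C[C@@H](C)CCC/C(C)=C/C=C/c1cocc1Cc1ccoc1 | intermediate
15 | {(3S,7E,9E)-10-[4-(furan-3-ylmethyl)furan-3-yl]-3,7-dimethyldeca-7,9-dien-1-yn-1-yl}lithium | [Li]C#C[C@@H](C)CCC/C(C)=C/C=C/c1cocc1Cc1ccoc1 | intermediate (not isolated)
16 | (6S,10E,12E)-13-[4-(furan-3-ylmethyl)furan-3-yl]-6,10-dimethyltrideca-10,12-dien-4-yn-3-one | CCC(=O)C#C[C@@H](C)CCC/C(C)=C/C=C/c1cocc1Cc1ccoc1 | intermediate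
17 | (6S,10E,12E)-13-[4-(furan-3-ylmethyl)furan-3-yl]-2,6,10-trimethyl-3-oxotrideca-10,12-dien-4-ynoic acid (present as its MTBD-H+ carboxylate; C2 not defined) | OC(=O)C(C)C(=O)C#C[C@@H](C)CCC/C(C)=C/C=C/c1cocc1Cc1ccoc1 | intermediate (not isolated)
18 | (5Z)-5-{(2S,6E,8E)-9-[4-(furan-3-ylmethyl)furan-3-yl]-2,6-dimethylnona-6,8-dien-1-ylidene}-4-hydroxy-3-methylfuran-2(5H)-one | CC1=C(O)/C(=C/[C@@H](C)CCC/C(C)=C/C=C/c2cocc2Cc2ccoc2)OC1=O | target

**Step count and risks**

Total step count: 10 (steps 1–3 to aldehyde 7; steps 4–10 from geranyl bromide to 18).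
Longest linear sequence: 7 steps (steps 4–10; the branch through steps 1–3 and 7–10 is also 7).

The three steps most likely to fail are step 10, step 6 and step 7.

Step 10 (the proposed new step). The risks are epimerisation at C2' through deprotonation at the propargylic carbon of 16, 6-endo closure to the isomeric pyranone, and weak activation of the alkyl alkyne. The fallback replaces the closure by the established aldol, dehydration and demethylation sequence for 5-ylidene tetronic acids. It sets out from alcohol 12, which is oxidised with Dess–Martin periodinane to aldehyde 13, now isolated. Commercial 4-hydroxy-3-methylfuran-2(5H)-one is O-methylated (Me2SO4, K2CO3, acetone) to 4-methoxy-3-methylfuran-2(5H)-one F1. Its C5 lithium anion (LiN(i-Pr)2, THF, −78 °C) adds to 13 to give the aldol adduct F2, a diastereomer mixture at the two new centres, both of which are destroyed later. MsCl/Et3N converts it into the mesylate F3, and DBU eliminates this to the (5Z)-ylidene methyl tetronate F4, the thermodynamically favoured isomer. Cleavage of the methyl ether with n-PrSLi in HMPA at 25 °C comes back to the route at 18.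

Step 6. The risks are moderate ee for a 2-methyl-substituted allylic alcohol, an unexpected facial sense, or poisoning by selenium traces from step 5. The fallback moves the directing group from hydroxyl to carboxylate. It sets out from 10: MnO2 in CH2Cl2 gives the enal F5, and Pinnick oxidation (NaClO2, NaH2PO4, 2-methyl-2-butene, t-BuOH/H2O) gives the (2E)-acid F6. Ru(OAc)2[(S)-H8-BINAP] under H2 (4 atm, MeOH) reduces only the tiglic-acid-type alkene to the (2S)-acid F7, by analogy with tiglic acid giving (S)-2-methylbutanoic acid. Activation as the isobutyl mixed anhydride F8 (i-BuOCOCl, N-methylmorpholine, THF, −15 °C) and reduction with NaBH4 (THF/H2O, 0 °C) comes back to the route at 11.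

Step 7. The risks are an E/Z mixture at C8'=C9', partial scrambling of the 6'E alkene through the allylic anion, or a sluggish electron-rich aldehyde. The fallback forms the furan–C9' bond by a Heck reaction instead of forming the alkene by carbonyl olefination. It sets out from 11 and 5: phosphonate 11 is olefinated with paraformaldehyde (KOtBu, THF, 0 °C → rt) to the terminal diene F9. Heck arylation of F9 with bromide 5 (Pd(OAc)2 5 mol %, P(o-tol)3, Et3N, DMF, 90 °C) gives the E,E diene and comes back to the route at 12; step 3 is then not needed.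

**Further compounds**

F1 | step 10 | 4-methoxy-3-methylfuran-2(5H)-one | COC1=C(C)C(=O)OC1
F2 | step 10 | 5-{(2S,6E,8E)-9-[4-(furan-3-ylmethyl)furan-3-yl]-1-hydroxy-2,6-dimethylnona-6,8-dien-1-yl}-4-methoxy-3-methylfuran-2(5H)-one (diastereomer mixture at C5 and C1') | COC1=C(C)C(=O)OC1C(O)[C@@H](C)CCC/C(C)=C/C=C/c1cocc1Cc1ccoc1
F3 | step 10 | methanesulfonate of F2 | COC1=C(C)C(=O)OC1C(OS(C)(=O)=O)[C@@H](C)CCC/C(C)=C/C=C/c1cocc1Cc1ccoc1
F4 | step 10 | (5Z)-5-{(2S,6E,8E)-9-[4-(furan-3-ylmethyl)furan-3-yl]-2,6-dimethylnona-6,8-dien-1-ylidene}-4-methoxy-3-methylfuran-2(5H)-one | CC1=C(OC)/C(=C/[C@@H](C)CCC/C(C)=C/C=C/c2cocc2Cc2ccoc2)OC1=O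
F5 | step 6 | diethyl [(2E,6E)-3,7-dimethyl-8-oxoocta-2,6-dien-1-yl]phosphonate | O=C/C(C)=C/CC/C(C)=C/CP(=O)(OCC)OCC
F6 | step 6 | (2E,6E)-8-(diethoxyphosphoryl)-2,6-dimethylocta-2,6-dienoic acid | OC(=O)/C(C)=C/CC/C(C)=C/CP(=O)(OCC)OCC
F7 | step 6 | (2S,6E)-8-(diethoxyphosphoryl)-2,6-dimethyloct-6-enoic acid | OC(=O)[C@@H](C)CCC/C(C)=C/CP(=O)(OCC)OCC
F8 | step 6 | isobutyl carbonic mixed anhydride of F7 | CC(C)COC(=O)OC(=O)[C@@H](C)CCC/C(C)=C/CP(=O)(OCC)OCC
F9 | step 7 | (2S,6E)-2,6-dimethylnona-6,8-dien-1-ol | OC[C@@H](C)CCC/C(C)=C/C=C
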